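Readings and results were computed from invented constants, noise included.

A small charge of precatalyst need not be working free catalyst from the first second, and the two runs let us test that on the substrate.

| flask | substrate | partner | second catalyst | precatalyst | remark |
|---|---|---|---|---|---|
| noon | 0.010 M | 1 equiv | 10 mol% | 7.7 mol% | the very flask that is asked about, followed so far |
| midnight | 0.010 M | 1 equiv | 10 mol% | 5.2 mol% | run made earlier |
| flask | 0.010 M | 1.00 equiv | 10 mol% | 7.7 mol% |  |

- noon (time / s: product / %, substrate / %): 15.0: 69.1, 10.1; 40.0: 93.8, 0; 80.0: 97.2, 0; 120: 98.2, 0
- midnight (time / min: product / %, substrate / %): 0.333: 75.5, 6.9; 1.00: 95.8, 0; 2.00: 98.3, 0.1; 3.00: 98.9, 0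

(readings scatter by 0.3 percentage points)

- factor on the rate of making product when 50% of the substrate are converted if partner is charged twice over
- factor on the rate when 50% of the substrate are converted if precatalyst is charged at 1.5 mol% instead

We read the first row of each table and take the log loss of substrate, the natural log of charged over remaining. If free catalyst stood in proportion to the precatalyst charged from the start, log loss per precatalyst fraction and per time would match between runs. Instead it is 1.98 s⁻¹ in the noon run and a larger 2.57 s⁻¹ in the midnight run. If free catalyst instead grows in step with time, log loss goes as the precatalyst fraction times the square of time over a fixed time, and that fixed time reads 2.75 s in the noon run and 2.79 s in the midnight run. We keep their mean, 2.77 s, as the release time: the time at which the log loss of substrate would equal the precatalyst fraction charged.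

By our reckoning, the fraction of substrate lost per time at half conversion then goes as the square root of the precatalyst charged. We assume product follows that loss in a fixed share, so our factor for the lower charge is 0.441. Partner does not enter the substrate step and no run varied it, so this rule gives no factor for doubling it.

The forecast gives 1.17 (1.03 to 1.4) for doubled partner and 0.53 (0.4 to 0.68) for the lower charge, from “an apparent order of about 0.33–0.5”; that second factor is higher than ours.

The simulation gives 1.19 for doubled partner and 0.448 for the lower charge.

    precatalyst ⇌ free catalyst (K = 2.90, k = 0.0232 s⁻¹)
    partner + second catalyst + intermediate → second catalyst + product (k = 54400 M⁻² s⁻¹)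
    substrate + free catalyst → free catalyst + intermediate (k = 1310 M⁻¹ s⁻¹)

In this flask at 0.134 min, product forms at 0.0403 M min⁻¹, while intermediate is made 1.24 times as fast as it is used up. The release time puts half conversion in this flask at 0.138 min, and the flask reaches it at 0.134 min; with precatalyst charged at 1.5 mol%, the same reckoning puts it at 0.314 min.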